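**Retrosynthetic overview**
1. Target ⇒ acid removal of Boc and MOM groups and N-methylation of a fully protected 8-[(R)-N-Boc-pyrrolidin-2-yl]flavone (last step).
2. C8–C2′ bond ⇒ 8-bromoflavone + (S)-N-Boc-pyrrolidin-2-ylzinc chloride, made from Cs-symmetric N-Boc-pyrrolidine by sparteine-controlled removal of one of its two enantiotopic α-hydrogens; this late Negishi coupling sets the only stereocentre.
3. Ring C ⇒ carbonylative annulation of a 2-bromo-6-iodophenol (reacting at C–I only) with a 4-(methoxymethoxy)phenylacetylene and CO.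
4. Bromo-iodophenol ⇒ C2v-symmetric 4-methoxy-3,5-bis(methoxymethoxy)phenol (from 2-methoxyresorcinol by MOM protection and C–H borylation/oxidation), desymmetrised by Br then I; alkyne ⇒ 4-hydroxybenzaldehyde.
5. Ring order: rings A and B and the pyrrolidine are bought as rings; ring C is the only ring formed (step 6), and the pyrrolidine is attached afterwards (step 7).

Assumption: the stereocentre in the SMILES is (R) at pyrrolidine C2 (N > aryl > CH2 > H), and every reagent named without a compound number is bought.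

**Step 1**
Reactants: 1 2-methoxybenzene-1,3-diol (2-methoxyresorcinol)
Product: 2 2-methoxy-1,3-bis(methoxymethoxy)benzene
Conditions: NaH (2.4 equiv), MOMCl (2.4 equiv), DMF, 0 → 23 °C
Reagents that add atoms: chloromethyl methyl ether (MOMCl), COCCl
Why: Williamson-type O-alkylation (MOM protection) of both phenoxides gives base-stable acetals that survive the organometallic steps and are removed by acid at the end.

**Step 2**
Reactants: 2 2-methoxy-1,3-bis(methoxymethoxy)benzene
Product: 4 4-methoxy-3,5-bis(methoxymethoxy)phenol, via aryl pinacol boronate 3 (not isolated)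
Conditions: [Ir(OMe)(cod)]2 (1.5 mol %), dtbpy (3 mol %), B2pin2 (0.55 equiv), THF, 80 °C; then 30 % H2O2, aq NaOH, 0 °C
Reagents that add atoms: bis(pinacolato)diboron, CC1(C)OB(OC1(C)C)B1OC(C)(C)C(C)(C)O1 (Bpin of 3); hydrogen peroxide, OO (phenol oxygen of 4)
Why: sterically controlled iridium-catalysed C–H borylation reacts only at C5, the one ring C–H without an ortho substituent, and oxidation of the C–B bond gives the C2v-symmetric phenol (one-pot borylation/oxidation).

**Step 3**
Reactants: 4 4-methoxy-3,5-bis(methoxymethoxy)phenol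
Product: 6 2-bromo-6-iodo-4-methoxy-3,5-bis(methoxymethoxy)phenol, via monobromophenol 5 (not isolated)
Conditions: NBS (1.0 equiv), CH2Cl2, −78 → 0 °C; then NIS (1.05 equiv), 0 → 23 °C
Reagents that add atoms: N-bromosuccinimide, O=C1CCC(=O)N1Br; N-iodosuccinimide, O=C1CCC(=O)N1I
Why: electrophilic aromatic halogenation ortho to the free phenol, where the two equivalent ortho C–H bonds are the only ones left, so one equivalent of NBS brominates one of them and NIS then iodinates the other, giving two halogens of different reactivity in one operation.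

**Step 4**
Reactants: 7 4-hydroxybenzaldehyde
Product: 8 4-(methoxymethoxy)benzaldehyde
Conditions: MOMCl (1.3 equiv), i-Pr2NEt (1.5 equiv), CH2Cl2, 0 → 23 °C
Reagents that add atoms: chloromethyl methyl ether (MOMCl), COCCl
Why: MOM protection (O-alkylation) of the phenol, so that the later organozinc is not quenched and all three phenol protecting groups fall off together at the end.

**Step 5**
Reactants: 8 4-(methoxymethoxy)benzaldehyde
Product: 9 1-ethynyl-4-(methoxymethoxy)benzene
Conditions: dimethyl (1-diazo-2-oxopropyl)phosphonate (1.2 equiv), K2CO3 (2 equiv), MeOH, 23 °C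
Reagents that add atoms: Ohira–Bestmann reagent, COP(=O)(OC)C(=[N+]=[N-])C(C)=O
Why: Seyferth–Gilbert homologation in its Ohira–Bestmann form, in which methanolysis of the acetyl group releases the diazomethylphosphonate anion that olefinates the aldehyde and loses N2 to give the terminal alkyne under conditions harmless to the MOM ether.

**Step 6**
Reactants: 6 2-bromo-6-iodo-4-methoxy-3,5-bis(methoxymethoxy)phenol; 9 1-ethynyl-4-(methoxymethoxy)benzene
Product: 11 8-bromo-6-methoxy-5,7-bis(methoxymethoxy)-2-[4-(methoxymethoxy)phenyl]-4H-chromen-4-one, via ortho-hydroxyaryl ynone 10 (not isolated)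
Conditions: PdCl2(PPh3)2 (5 mol %), dppp (5 mol %), CO (1 atm), Et2NH, DMF, 45 °C
Reagents that add atoms: carbon monoxide, [C-]#[O+]
Why: carbonylative Sonogashira coupling followed by 6-endo oxa-Michael annulation, in which zerovalent palladium inserts into the C–I bond only, CO insertion and alkynylation give ynone 10, and Et2NH adds to the ynone and is expelled by the ortho phenol so that ring C closes as the flavone and not the aurone, leaving the bromine at C8.

**Step 7**
Reactants: 11 8-bromo-6-methoxy-5,7-bis(methoxymethoxy)-2-[4-(methoxymethoxy)phenyl]-4H-chromen-4-one; 12 tert-butyl pyrrolidine-1-carboxylate (N-Boc-pyrrolidine, 1.3 equiv)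
Product: 15 tert-butyl (2R)-2-{6-methoxy-5,7-bis(methoxymethoxy)-2-[4-(methoxymethoxy)phenyl]-4-oxo-4H-chromen-8-yl}pyrrolidine-1-carboxylate, via (S)-2-lithio-N-Boc-pyrrolidine 13 (not isolated), via (S)-N-Boc-pyrrolidin-2-ylzinc chloride 14 (not isolated)
Conditions: s-BuLi (1.3 equiv), (−)-sparteine (1.3 equiv), MTBE, −78 °C, 3 h; ZnCl2 (1.4 equiv, THF), −78 → 23 °C; then 11, Pd(OAc)2 (5 mol %), t-Bu3P·HBF4 (6 mol %), 23 → 50 °C
Reagents that add atoms: s-BuLi, CCC(C)[Li] (Li of 13); ZnCl2, Cl[Zn]Cl (ZnCl of 14)
Why: Beak-type sparteine-mediated asymmetric deprotonation followed by Negishi coupling, in which s-BuLi/(−)-sparteine removes the pro-S α-hydrogen of the Cs-symmetric carbamate and both the Li→Zn transmetalation and the palladium-catalysed coupling go with retention, so the C8–C2′ bond forms with the (R) configuration (about 96:4 er is typical for this reaction type).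

**Step 8**
Reactants: 15 tert-butyl (2R)-2-{6-methoxy-5,7-bis(methoxymethoxy)-2-[4-(methoxymethoxy)phenyl]-4-oxo-4H-chromen-8-yl}pyrrolidine-1-carboxylate
Product: 17 5,7-dihydroxy-2-(4-hydroxyphenyl)-6-methoxy-8-[(2R)-1-methylpyrrolidin-2-yl]-4H-chromen-4-one (target), via nor-amine hydrochloride 16 (not isolated)
Conditions: 3 M HCl in MeOH, 23 °C, 16 h; evaporate; then 37 % aq HCHO (2 equiv), 2-picoline–borane (1.5 equiv), MeOH, 0 → 23 °C; NaHCO3 work-up
Reagents that add atoms: hydrogen chloride, Cl (chloride of 16); formaldehyde, C=O (N-methyl carbon of 17)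
Why: acidolysis removes the Boc group and the three MOM acetals while the aryl methyl ether survives, and Borch-type reductive amination with formaldehyde methylates the secondary amine without touching the stereocentre, the mixture being kept acidic and at or below room temperature because a free ortho-hydroxybenzylamine can racemise by retro-Mannich ring opening when heated.

**Compound list**
1 | 2-methoxybenzene-1,3-diol (2-methoxyresorcinol) | COc1c(O)cccc1O | starting material
2 | 2-methoxy-1,3-bis(methoxymethoxy)benzene | COCOc1cccc(OCOC)c1OC | intermediate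
3 | 2-[4-methoxy-3,5-bis(methoxymethoxy)phenyl]-4,4,5,5-tetramethyl-1,3,2-dioxaborolane | COCOc1cc(cc(OCOC)c1OC)B1OC(C)(C)C(C)(C)O1 | intermediate
4 | 4-methoxy-3,5-bis(methoxymethoxy)phenol | COCOc1cc(O)cc(OCOC)c1OC | intermediate
5 | 2-bromo-4-methoxy-3,5-bis(methoxymethoxy)phenol | COCOc1cc(O)c(Br)c(OCOC)c1OC | intermediate
6 | 2-bromo-6-iodo-4-methoxy-3,5-bis(methoxymethoxy)phenol | COCOc1c(I)c(O)c(Br)c(OCOC)c1OC | intermediate
7 | 4-hydroxybenzaldehyde | O=Cc1ccc(O)cc1 | starting material
8 | 4-(methoxymethoxy)benzaldehyde | COCOc1ccc(C=O)cc1 | intermediate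
9 | 1-ethynyl-4-(methoxymethoxy)benzene | COCOc1ccc(C#C)cc1 | intermediate
10 | 1-[3-bromo-2-hydroxy-5-methoxy-4,6-bis(methoxymethoxy)phenyl]-3-[4-(methoxymethoxy)phenyl]prop-2-yn-1-one | COCOc1ccc(cc1)C#CC(=O)c1c(O)c(Br)c(OCOC)c(OC)c1OCOC | intermediate
11 | 8-bromo-6-methoxy-5,7-bis(methoxymethoxy)-2-[4-(methoxymethoxy)phenyl]-4H-chromen-4-one | COc1c(OCOC)c(Br)c2oc(-c3ccc(OCOC)cc3)cc(=O)c2c1OCOC | intermediate
12 | tert-butyl pyrrolidine-1-carboxylate | CC(C)(C)OC(=O)N1CCCC1 | starting material
13 | tert-butyl (2S)-2-lithiopyrrolidine-1-carboxylate ((−)-sparteine complex) | [Li][C@H]1CCCN1C(=O)OC(C)(C)C | intermediate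
14 | [(2S)-1-(tert-butoxycarbonyl)pyrrolidin-2-yl]zinc chloride | Cl[Zn][C@H]1CCCN1C(=O)OC(C)(C)C | intermediate
15 | tert-butyl (2R)-2-{6-methoxy-5,7-bis(methoxymethoxy)-2-[4-(methoxymethoxy)phenyl]-4-oxo-4H-chromen-8-yl}pyrrolidine-1-carboxylate | COc1c(OCOC)c([C@H]2CCCN2C(=O)OC(C)(C)C)c2oc(-c3ccc(OCOC)cc3)cc(=O)c2c1OCOC | intermediate
16 | 5,7-dihydroxy-2-(4-hydroxyphenyl)-6-methoxy-8-[(2R)-pyrrolidin-2-yl]-4H-chromen-4-one hydrochloride | Cl.COc1c(O)c([C@H]2CCCN2)c2oc(-c3ccc(O)cc3)cc(=O)c2c1O | intermediate
17 | 5,7-dihydroxy-2-(4-hydroxyphenyl)-6-methoxy-8-[(2R)-1-methylpyrrolidin-2-yl]-4H-chromen-4-one | COc1c(O)c([C@H]2CCCN2C)c2oc(-c3ccc(O)cc3)cc(=O)c2c1O | target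

**Step count**
Total: 8 steps. Longest linear sequence: 6 steps (1, 2, 3, 6, 7, 8); steps 4 and 5 form the two-step alkyne branch.

**Steps most likely to fail and fallbacks**

Step 7 is the riskiest. The C8–Br bond is flanked by the ring oxygen and a MOM ether, so reductive elimination may be slow enough for β-hydride elimination to win, which would give debrominated flavone and N-Boc-2-pyrroline. The fallback sets out from 11 and builds the stereocentre by asymmetric imine reduction instead of cross-coupling at sp3 carbon. Sonogashira coupling of 11 with but-3-yn-1-amine (PdCl2(PPh3)2, CuI, Et3N, DMF, 60 °C), the least sterically demanding C–C coupling, gives the aminoalkyne 8-(4-aminobut-1-yn-1-yl)-6-methoxy-5,7-bis(methoxymethoxy)-2-[4-(methoxymethoxy)phenyl]-4H-chromen-4-one F4. AgOTf-catalysed 5-endo-dig hydroamination (MeCN, 60 °C) then gives the cyclic imine 8-(3,4-dihydro-2H-pyrrol-5-yl)-6-methoxy-5,7-bis(methoxymethoxy)-2-[4-(methoxymethoxy)phenyl]-4H-chromen-4-one F5. Reduction of its C=N bond with an imine reductase of the enantiopreference that delivers the (R)-amine (NADPH, glucose/glucose dehydrogenase recycling, pH 7.5 buffer with DMSO) gives 6-methoxy-5,7-bis(methoxymethoxy)-2-[4-(methoxymethoxy)phenyl]-8-[(2R)-pyrrolidin-2-yl]-4H-chromen-4-one F6. Treatment with 3 M HCl in MeOH removes the MOM groups and the route is rejoined at 16, which is methylated as in the second half of step 8.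

Step 6 can fail by aminocarbonylation to the diethylamide, by aurone formation, or by insertion into the C–Br bond. The fallback sets out from 6 and 9 and makes the aryl–carbonyl bond by organomagnesium acylation instead of palladium carbonylation. Alkyne 9 is deprotonated (n-BuLi, THF, −78 °C) and quenched with N-methoxy-N-methylcarbamoyl chloride to give the Weinreb ynamide N-methoxy-N-methyl-3-[4-(methoxymethoxy)phenyl]prop-2-ynamide F3. Phenol 6 is deprotonated with MeMgCl (1 equiv), subjected to selective iodine–magnesium exchange with i-PrMgCl·LiCl (THF, −20 °C), and acylated with F3. After NH4Cl work-up this gives ynone 10, isolated this time, where the route is rejoined; Et2NH in EtOH at 23 °C closes it to 11.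

Step 3 can fail by over-halogenation (dibromide, diiodide) or by oxidation of the very electron-rich hydroquinone monoether to a quinone. The fallback sets out from 4 and moves the bromination to the flavone stage. NIS alone (1.0 equiv, CH2Cl2, −40 °C) gives 2-iodo-4-methoxy-3,5-bis(methoxymethoxy)phenol F1. The carbonylative annulation of step 6 with 9 then gives 6-methoxy-5,7-bis(methoxymethoxy)-2-[4-(methoxymethoxy)phenyl]-4H-chromen-4-one F2. NBS (DMF, 0 °C) brominates F2 at C8, the only free and most activated position of ring A, and the route is rejoined at 11. This costs one extra step in the linear sequence.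

**Further compounds**
F1 | step 3 | 2-iodo-4-methoxy-3,5-bis(methoxymethoxy)phenol | COCOc1cc(O)c(I)c(OCOC)c1OC
F2 | step 3 | 6-methoxy-5,7-bis(methoxymethoxy)-2-[4-(methoxymethoxy)phenyl]-4H-chromen-4-one | COc1c(OCOC)cc2oc(-c3ccc(OCOC)cc3)cc(=O)c2c1OCOC
F3 | step 6 | N-methoxy-N-methyl-3-[4-(methoxymethoxy)phenyl]prop-2-ynamide | COCOc1ccc(cc1)C#CC(=O)N(C)OC
F4 | step 7 | 8-(4-aminobut-1-yn-1-yl)-6-methoxy-5,7-bis(methoxymethoxy)-2-[4-(methoxymethoxy)phenyl]-4H-chromen-4-one | COc1c(OCOC)c(C#CCCN)c2oc(-c3ccc(OCOC)cc3)cc(=O)c2c1OCOC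
F5 | step 7 | 8-(3,4-dihydro-2H-pyrrol-5-yl)-6-methoxy-5,7-bis(methoxymethoxy)-2-[4-(methoxymethoxy)phenyl]-4H-chromen-4-one | COc1c(OCOC)c(C2=NCCC2)c2oc(-c3ccc(OCOC)cc3)cc(=O)c2c1OCOC
F6 | step 7 | 6-methoxy-5,7-bis(methoxymethoxy)-2-[4-(methoxymethoxy)phenyl]-8-[(2R)-pyrrolidin-2-yl]-4H-chromen-4-one | COc1c(OCOC)c([C@H]2CCCN2)c2oc(-c3ccc(OCOC)cc3)cc(=O)c2c1OCOC
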